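**Retrosynthetic overview**
- The strategy rests on the quaternary C1, shared by ring A (C1–C2–C3–C4–C5) and the bridged ring B (C1–C5–C6–C7–C11). An alkyne on C6 and an exocyclic C1=C2 alkene on ring C are stitched with CO, placed temporarily at C3, in a cobalt-mediated [2+2+1] cycloaddition (bonds C1–C5, C2–C3, C3–C4).
- Ring C comes from methyl 3-oxocyclohex-1-ene-1-carboxylate: Nicholas alkylation at C7 (C6–C7), C1 methylenation, and a reagent-controlled C10 reduction that also resolves the racemate. A silicon tether from O10 and ring-closing metathesis fix C1=C2 as Z (C15 cis to C10); the Co2(CO)6 unit from the Nicholas step is kept as alkyne mask and cycloaddition reagent.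
- After the key step: C3 oxygen removed with delivery of hydrogen to C5 through an allylic diazene, C3=C4 saturated, tether cleaved, methyl ester exchanged for allyl, C10 acylated with the Z hydroxy acid (from oct-7-yn-1-ol and 8-bromooctanoic acid), C15 oxidised, allyl and silyl groups removed.
- Ring order: ring C (starting enone), then rings B and A together in step 9.

Key step: step 9

Assumption: the target SMILES is read literally. It places H-5 on the C11 side of the C5–C6 bridge (anti to C10), so rings A and B are trans-fused across C1–C5; hydrogen is therefore delivered to C5 intramolecularly on that face, not by an undirected reduction. Compounds 8–11 are racemic and are drawn as the enantiomer that is carried on.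

**Route**

Step 1
Reactants: 1 1-hydroxypropan-2-one
Product: 2 1-[(triisopropylsilyl)oxy]propan-2-one
Conditions: i-Pr3SiCl, imidazole, DMF, rt
Reagents that add atoms: triisopropylsilyl chloride, CC(C)[Si](Cl)(C(C)C)C(C)C
Why: Imidazole-promoted silylation of the primary alcohol gives a silyl ether that cannot take part as a neighbouring group in the later ionisation; no stereocenter.

Step 2
Reactants: 2 silyloxy ketone
Product: 3 racemic 2-methyl-1-[(triisopropylsilyl)oxy]but-3-yn-2-ol
Conditions: HC≡CMgBr, THF, 0 °C; H2O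
Reagents that add atoms: ethynylmagnesium bromide, C#C[Mg]Br
Why: Grignard 1,2-addition to the ketone gives the tertiary propargylic alcohol; its configuration is irrelevant because the carbinol carbon (C6) is ionised in step 4.

Step 3
Reactants: 4 methyl 3-oxocyclohex-1-ene-1-carboxylate
Product: 5 methyl 5-[(tert-butyldimethylsilyl)oxy]cyclohexa-1,5-diene-1-carboxylate
Conditions: TBSOTf, Et3N, CH2Cl2, 0 °C → rt
Reagents that add atoms: tert-butyldimethylsilyl trifluoromethanesulfonate, CC(C)(C)[Si](C)(C)OS(=O)(=O)C(F)(F)F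
Why: Soft enolisation with silyl triflate and amine under equilibrating conditions should give the linearly conjugated dienol ether C10(OSi)=C9–C8=C7 (γ-deprotonation), as with other β,β-disubstituted cyclohexenones; no stereocenter.

Step 4
Reactants: 3 racemic propargylic alcohol; 5 silyl dienol ether
Product: 8 cobalt-complexed C7-alkylated enone (racemic), via hexacarbonyldicobalt complex 6 (not isolated), via propargylic cation 7 (not isolated)
Conditions: Co2(CO)8, CH2Cl2, rt; then 5, BF3·OEt2, −78 → −30 °C
Reagents that add atoms: octacarbonyldicobalt Co2(CO)8, O=C=[Co](=C=O)(=C=O)(=C=O)[Co](=C=O)(=C=O)(=C=O)=C=O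
Why: Nicholas reaction: BF3 ionises the complexed alcohol to cation 7, which the dienol ether captures at its terminal γ-carbon C7 (vinylogous Mukaiyama-type alkylation that re-forms the enone); in the open transition state the Co2(CO)6–alkyne unit should lie anti to C8, CH2OTIPS beside H-7 and the methyl over the ring, giving the C6/C7 relative configuration drawn, and the other C6 epimer is removed by chromatography and can be recycled by DBU epimerisation at C7, the vinylogous α-position.

Step 5
Reactants: 8 cobalt-complexed enone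
Product: 11 C1-methylene dienone (racemic), via Mannich base 9 (not isolated), via ammonium iodide 10 (not isolated)
Conditions: LiN(SiMe3)2, THF, −78 °C; Me2N=CH2+ I−, −78 → 0 °C; MeI, CH2Cl2, rt; aq. NaHCO3, 0 °C
Reagents that add atoms: N,N-dimethylmethyleneiminium iodide (Eschenmoser's salt), C=[N+](C)C.[I-]
Why: Mannich reaction of the kinetic α'-enolate at C1, N-methylation and E1cB loss of trimethylamine install the exocyclic methylene, the bicarbonate elimination avoiding deprotonation at C7 that would aromatise the ring; no new stereocenter.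

Step 6
Reactants: 11 racemic dienone
Product: 12 trans-dienol (single enantiomer)
Conditions: (R)-Me-CBS oxazaborolidine, BH3·SMe2, toluene, −40 °C; MeOH
Reagents that add atoms: none
Why: Corey–Bakshi–Shibata reduction run as a divergent reaction on the racemate: with the fully substituted C1 as the large flank the catalyst delivers hydride to the same carbonyl face in both enantiomers, so the needed enantiomer gives the trans-dienol (hydride syn to the C7 arm, against the substrate bias) while its mirror image gives the cis-dienol, which is removed by chromatography; this sets C10 and the absolute configuration.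

Step 7
Reactants: 12 trans-dienol
Product: 14 C10 allyloxy(diisopropyl)silyl ether, via chlorosilyl ether 13 (not isolated)
Conditions: i-Pr2SiCl2 (excess), imidazole, CH2Cl2, 0 °C; evaporate; allyl alcohol, imidazole, CH2Cl2, rt
Reagents that add atoms: dichlorodiisopropylsilane, CC(C)[Si](Cl)(Cl)C(C)C; allyl alcohol, C=CCO
Why: Stepwise silylation builds a temporary silicon tether: the hindered secondary alcohol reacts once with excess dichlorosilane and the remaining Si–Cl is capped by allyl alcohol; no new stereocenter.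

Step 8
Reactants: 14 silicon-tethered diene
Product: 15 Pauson–Khand precursor (silylene-bridged Z-alkene, cobalt-complexed alkyne)
Conditions: second-generation Grubbs catalyst RuCl2(=CHPh)(PCy3)(H2IMes), CH2Cl2, 40 °C
Reagents that add atoms: none
Why: Ring-closing metathesis through the tether closes a seven-membered 1,3-dioxa-2-silacycloheptene, so the new trisubstituted C1=C2 alkene can only be Z (C15 cis to C10), while the Co2(CO)6 unit keeps the alkyne out of enyne metathesis.

Step 9
Reactants: 15 Pauson–Khand precursor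
Product: 16 tricyclic enone (C3 ketone, C4=C5)
Conditions: NMO, CH2Cl2, 0 °C → rt
Reagents that add atoms: none
Why: Pauson–Khand reaction: the N-oxide oxidises a CO ligand and opens a site on cobalt, the exocyclic C1=C2 alkene inserts into the Co–C5 bond (C1–C5), CO inserts and reductive elimination joins C3 to C2 and C4 to give the cyclopentenone. The closest known case is the cyclisation of an exocyclic methylene on a cyclohexane carrying a quaternary propargylic arm to the cedrane tricycle; here the alkene is trisubstituted and held in the silylene ring. Ring B (C1–C5–C6–C7–C11) closes by 5-exo attack of the C6-tethered alkyne carbon C5 on C1 and is bridged across ring C; ring A (C1–C2–C3–C4–C5) closes in the same event as the cyclopentenone from C4≡C5, C1=C2 and CO. C1 is fixed by the tether, because the alkyne on the C7 arm reaches only the alkene face on its own side of ring C, and C2 follows from syn addition across the Z alkene, which places C15 on the side of C10 where the silylene holds it. The step must take C1=C2 in preference to the C8=C9 enoate, which the alkyne cannot reach; the quaternary C6 keeps alkyne and alkene close and the silylene ring lies on the face opposite to the incoming alkyne.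

Step 10
Reactants: 16 tricyclic enone
Product: 17 C3 allylic alcohol (hydroxyl cis to C15)
Conditions: NaBH4, CeCl3·7H2O, MeOH/THF, −78 °C
Reagents that add atoms: none
Why: Luche 1,2-reduction of the cyclopentenone leaves the enoate alone, and hydride should add to C3 from the face away from the adjacent C15 and the silylene ring, placing the hydroxyl cis to C15.

Step 11
Reactants: 17 allylic alcohol
Product: 20 C3=C4 alkene with H-5 on the C11 side, via sulfonylhydrazone adduct 18 (not isolated), via allylic diazene 19 (not isolated)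
Conditions: PPh3, DEAD, N-isopropylidene-N'-(2-nitrobenzenesulfonyl)hydrazine (IPNBSH), THF, 0 → 23 °C; then CF3CH2OH/H2O, 23 °C
Reagents that add atoms: none
Why: Reductive allylic transposition: Mitsunobu displacement inverts C3, hydrolysis and loss of sulfinate give the monoalkyl diazene, and its retro-ene loss of N2 delivers hydrogen suprafacially to C5 on the face that carried nitrogen (the C11 side), which sets C5 as drawn, removes the C3 oxygen and moves the alkene to C3=C4.

Step 12
Reactants: 20 C3=C4 alkene
Product: 21 tricycle with saturated ring A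
Conditions: 2-nitrobenzenesulfonohydrazide, Et3N, CH2Cl2, rt
Reagents that add atoms: none
Why: Diimide reduction is selective for the strained cis-disubstituted cyclopentene over the trisubstituted conjugated enoate; no new stereocenter.

Step 13
Reactants: 21 silylene-protected tricycle
Product: 22 C10,C15-diol
Conditions: HF·pyridine, pyridine, THF, 0 °C
Reagents that add atoms: none
Why: Fluoride cleaves the dialkoxysilane far faster than the neopentyl triisopropylsilyl ether at C13; no stereocenter is touched.

Step 14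
Reactants: 22 diol methyl ester
Product: 23 diol carboxylic acid
Conditions: LiOH, THF/MeOH/H2O, 45 °C; then 1 M HCl to pH 3
Reagents that add atoms: lithium hydroxide, [Li+].[OH-]
Why: Saponification of the conjugated methyl ester is done here, while no other ester and no aldehyde are present (a late hydrolysis could not spare the C10 ester).

Step 15
Reactants: 23 diol carboxylic acid
Product: 24 allyl ester diol
Conditions: allyl bromide, KHCO3, DMF, rt
Reagents that add atoms: allyl bromide, C=CCBr
Why: SN2 O-alkylation of the carboxylate is chemoselective over the two hydroxyls and gives an ester that can be removed under neutral conditions at the end.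

Step 16
Reactants: 24 allyl ester diol
Product: 25 C15 triethylsilyl ether
Conditions: Et3SiCl, imidazole, CH2Cl2, −40 °C
Reagents that add atoms: chlorotriethylsilane, CC[Si](Cl)(CC)CC
Why: Silylation discriminates the primary C15 hydroxyl from the hindered secondary allylic C10 hydroxyl next to the quaternary C1.

Step 17
Reactants: 26 oct-7-yn-1-ol
Product: 27 triisopropyl(oct-7-yn-1-yloxy)silane
Conditions: i-Pr3SiCl, imidazole, DMF, rt
Reagents that add atoms: triisopropylsilyl chloride, CC(C)[Si](Cl)(C(C)C)C(C)C
Why: Silyl ether formation protects the hydroxyl for the acetylide chemistry and the later esterification.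

Step 18
Reactants: 27 silyl-protected alkyne; 28 8-bromooctanoic acid
Product: 31 16-[(triisopropylsilyl)oxy]hexadec-9-ynoic acid, via lithium acetylide 29 (not isolated), via lithium 8-bromooctanoate 30 (not isolated)
Conditions: 27, n-BuLi, THF, −78 °C; 28, LiN(SiMe3)2, THF, −78 °C; combine, DMPU, 0 °C → rt; 1 M HCl
Reagents that add atoms: none
Why: SN2 alkylation of the lithium acetylide by the primary bromide, the acid being carried as its lithium carboxylate, joins the two C8 pieces with the triple bond at C9–C10.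

Step 19
Reactants: 31 ynoic acid
Product: 32 (9Z)-16-[(triisopropylsilyl)oxy]hexadec-9-enoic acid
Conditions: H2 (1 atm), Lindlar catalyst (Pd/CaCO3, Pb(OAc)2), quinoline, EtOAc, rt
Reagents that add atoms: none
Why: Lindlar semi-hydrogenation adds H2 syn to the alkyne and stops at the Z alkene.

Step 20
Reactants: 25 C10 alcohol; 32 Z-enoic acid
Product: 34 C10 ester, via mixed anhydride 33 (not isolated)
Conditions: 32, 2,4,6-trichlorobenzoyl chloride, Et3N, toluene, rt; then 25, DMAP, toluene, rt → 40 °C
Reagents that add atoms: none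
Why: Yamaguchi esterification: the mixed anhydride and DMAP acylate the hindered secondary allylic alcohol on oxygen, so C10 keeps its configuration.

Step 21
Reactants: 34 C10 ester
Product: 35 C15 primary alcohol
Conditions: PPTS, MeOH/CH2Cl2, 0 °C
Reagents that add atoms: none
Why: Mild acid methanolysis removes the primary triethylsilyl ether and leaves both triisopropylsilyl ethers, the allyl ester and the C10 ester.

Step 22
Reactants: 35 primary alcohol
Product: 36 C15 aldehyde
Conditions: Dess–Martin periodinane, NaHCO3, CH2Cl2, 0 °C → rt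
Reagents that add atoms: none
Why: Dess–Martin oxidation under buffered, non-basic conditions gives the aldehyde without epimerising the adjacent C2.

Step 23
Reactants: 36 allyl ester aldehyde
Product: 37 C12 carboxylic acid
Conditions: Pd(PPh3)4 (cat.), sodium 4-methylbenzenesulfinate (TolSO2Na), THF/MeOH, rt; 0.1 M HCl
Reagents that add atoms: none
Why: Tsuji–Trost deallylation: zerovalent palladium forms the π-allyl complex from the allyl ester and the sulfinate traps it, freeing the acid under neutral conditions that spare the C10 ester, the aldehyde and the Z alkene.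

Step 24
Reactants: 37 bis-silyl acid
Product: 38 target, (1R,2S,5S,6S,7S,10S)-2-formyl-10-{[(9Z)-16-hydroxyhexadec-9-enoyl]oxy}-6-(hydroxymethyl)-6-methyltricyclo[5.3.1.0^1,5]undec-8-ene-8-carboxylic acid
Conditions: HF·pyridine, pyridine, THF, 0 °C → rt
Reagents that add atoms: none
Why: Fluoride cleavage of both primary triisopropylsilyl ethers under acidic, non-epimerising conditions gives the target.

**Compound list**
1 | 1-hydroxypropan-2-one | CC(=O)CO | starting material
2 | 1-[(triisopropylsilyl)oxy]propan-2-one | CC(=O)CO[Si](C(C)C)(C(C)C)C(C)C | intermediate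
3 | racemic 2-methyl-1-[(triisopropylsilyl)oxy]but-3-yn-2-ol | CC(O)(CO[Si](C(C)C)(C(C)C)C(C)C)C#C | intermediate
4 | methyl 3-oxocyclohex-1-ene-1-carboxylate | COC(=O)C1=CC(=O)CCC1 | starting material
5 | methyl 5-[(tert-butyldimethylsilyl)oxy]cyclohexa-1,5-diene-1-carboxylate | COC(=O)C1=CCCC(O[Si](C)(C)C(C)(C)C)=C1 | intermediate
6 | μ-alkyne Co2(CO)6 complex of 3 (not isolated) | CC(O)(CO[Si](C(C)C)(C(C)C)C(C)C)C12C3[Co]1(=C=O)(=C=O)(=C=O)[Co]23(=C=O)(=C=O)=C=O | intermediate
7 | Co2(CO)6-stabilised tertiary propargylic cation at C6 (not isolated) | C[C+](CO[Si](C(C)C)(C(C)C)C(C)C)C12C3[Co]1(=C=O)(=C=O)(=C=O)[Co]23(=C=O)(=C=O)=C=O | intermediate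
8 | ring C enone (C10 ketone, C8=C9 methyl ester) with C7 bearing quaternary C6 (CH3, CH2OTIPS, Co2(CO)6-complexed ethynyl); racemic, C6/C7 as in the target | O=C1CC[C@@H]([C@@](C)(CO[Si](C(C)C)(C(C)C)C(C)C)C56C7[Co]5(=C=O)(=C=O)(=C=O)[Co]67(=C=O)(=C=O)=C=O)C(C(=O)OC)=C1 | intermediate
9 | C1-(dimethylaminomethyl) derivative of 8, both C1 epimers (not isolated) | CN(C)CC1C[C@@H]([C@@](C)(CO[Si](C(C)C)(C(C)C)C(C)C)C56C7[Co]5(=C=O)(=C=O)(=C=O)[Co]67(=C=O)(=C=O)=C=O)C(C(=O)OC)=CC1=O | intermediate
10 | trimethylammonium iodide of 9 (not isolated) | C[N+](C)(C)CC1C[C@@H]([C@@](C)(CO[Si](C(C)C)(C(C)C)C(C)C)C56C7[Co]5(=C=O)(=C=O)(=C=O)[Co]67(=C=O)(=C=O)=C=O)C(C(=O)OC)=CC1=O.[I-] | intermediate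
11 | C1-methylene dienone (racemic), cobalt-complexed | C=C1C[C@@H]([C@@](C)(CO[Si](C(C)C)(C(C)C)C(C)C)C56C7[Co]5(=C=O)(=C=O)(=C=O)[Co]67(=C=O)(=C=O)=C=O)C(C(=O)OC)=CC1=O | intermediate
12 | trans-dienol: C10 hydroxyl trans to the C7 arm, C6, C7 and C10 as in the target, cobalt-complexed | C=C1C[C@@H]([C@@](C)(CO[Si](C(C)C)(C(C)C)C(C)C)C56C7[Co]5(=C=O)(=C=O)(=C=O)[Co]67(=C=O)(=C=O)=C=O)C(C(=O)OC)=C[C@@H]1O | intermediate
13 | C10 O-chloro(diisopropyl)silyl ether of 12 (not isolated) | C=C1C[C@@H]([C@@](C)(CO[Si](C(C)C)(C(C)C)C(C)C)C56C7[Co]5(=C=O)(=C=O)(=C=O)[Co]67(=C=O)(=C=O)=C=O)C(C(=O)OC)=C[C@@H]1O[Si](Cl)(C(C)C)C(C)C | intermediate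
14 | C10 O-[allyloxy(diisopropyl)silyl] ether of 12 | C=C1C[C@@H]([C@@](C)(CO[Si](C(C)C)(C(C)C)C(C)C)C56C7[Co]5(=C=O)(=C=O)(=C=O)[Co]67(=C=O)(=C=O)=C=O)C(C(=O)OC)=C[C@@H]1O[Si](C(C)C)(C(C)C)OCC=C | intermediate
15 | Pauson–Khand precursor: ring C with Z exocyclic C1=C2 inside a 2,2-diisopropyl-1,3-dioxa-2-silacycloheptene (O10–Si–O15), C7 arm with Co2(CO)6-complexed alkyne | C2/C=C1/C[C@@H]([C@@](C)(CO[Si](C(C)C)(C(C)C)C(C)C)C56C7[Co]5(=C=O)(=C=O)(=C=O)[Co]67(=C=O)(=C=O)=C=O)C(C(=O)OC)=C[C@@H]1O[Si](C(C)C)(C(C)C)O2 | intermediate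
16 | cedrane tricycle as C3-oxo C4=C5 enone, O10/O15 diisopropylsilylene, C13 OTIPS, C12 methyl ester | C[C@@]1(CO[Si](C(C)C)(C(C)C)C(C)C)[C@@H]2C[C@]3([C@@H](O[Si](C(C)C)(C(C)C)OC4)C=C2C(=O)OC)[C@@H]4C(=O)C=C13 | intermediate
17 | C3 allylic alcohol, hydroxyl cis to C15 | C[C@@]1(CO[Si](C(C)C)(C(C)C)C(C)C)[C@@H]2C[C@]3([C@@H](O[Si](C(C)C)(C(C)C)OC4)C=C2C(=O)OC)[C@@H]4[C@@H](O)C=C13 | intermediate
18 | C3 N-(isopropylideneamino)-2-nitrobenzenesulfonamide, C3 inverted (not isolated) | C[C@@]1(CO[Si](C(C)C)(C(C)C)C(C)C)[C@@H]2C[C@]3([C@@H](O[Si](C(C)C)(C(C)C)OC4)C=C2C(=O)OC)[C@@H]4[C@H](N(N=C(C)C)S(=O)(=O)c5ccccc5[N+](=O)[O-])C=C13 | intermediate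
19 | C3 monoalkyl diazene (not isolated) | C[C@@]1(CO[Si](C(C)C)(C(C)C)C(C)C)[C@@H]2C[C@]3([C@@H](O[Si](C(C)C)(C(C)C)OC4)C=C2C(=O)OC)[C@@H]4[C@H](N=N)C=C13 | intermediate
20 | C3=C4 alkene, H-5 on the C11 side | C[C@@]1(CO[Si](C(C)C)(C(C)C)C(C)C)[C@@H]2C[C@]3([C@@H](O[Si](C(C)C)(C(C)C)OC4)C=C2C(=O)OC)[C@@H]4C=C[C@@H]13 | intermediate
21 | tricycle with saturated ring A, silylene intact | C[C@@]1(CO[Si](C(C)C)(C(C)C)C(C)C)[C@@H]2C[C@]3([C@@H](O[Si](C(C)C)(C(C)C)OC4)C=C2C(=O)OC)[C@@H]4CC[C@@H]13 | intermediate
22 | C10,C15-diol, C12 methyl ester, C13 OTIPS | C[C@@]1(CO[Si](C(C)C)(C(C)C)C(C)C)[C@@H]2C[C@]3([C@@H](O)C=C2C(=O)OC)[C@@H](CO)CC[C@@H]13 | intermediate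
23 | C10,C15-diol C12 carboxylic acid | C[C@@]1(CO[Si](C(C)C)(C(C)C)C(C)C)[C@@H]2C[C@]3([C@@H](O)C=C2C(=O)O)[C@@H](CO)CC[C@@H]13 | intermediate
24 | C10,C15-diol C12 allyl ester | C[C@@]1(CO[Si](C(C)C)(C(C)C)C(C)C)[C@@H]2C[C@]3([C@@H](O)C=C2C(=O)OCC=C)[C@@H](CO)CC[C@@H]13 | intermediate
25 | C15 O-triethylsilyl ether, free C10 hydroxyl | C[C@@]1(CO[Si](C(C)C)(C(C)C)C(C)C)[C@@H]2C[C@]3([C@@H](O)C=C2C(=O)OCC=C)[C@@H](CO[Si](CC)(CC)CC)CC[C@@H]13 | intermediate
26 | oct-7-yn-1-ol | C#CCCCCCCO | starting material
27 | triisopropyl(oct-7-yn-1-yloxy)silane | C#CCCCCCCO[Si](C(C)C)(C(C)C)C(C)C | intermediate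
28 | 8-bromooctanoic acid | OC(=O)CCCCCCCBr | starting material
29 | lithium acetylide of 27 (not isolated) | [Li]C#CCCCCCCO[Si](C(C)C)(C(C)C)C(C)C | intermediate
30 | lithium 8-bromooctanoate (not isolated) | [Li+].[O-]C(=O)CCCCCCCBr | intermediate
31 | 16-[(triisopropylsilyl)oxy]hexadec-9-ynoic acid | OC(=O)CCCCCCCC#CCCCCCCO[Si](C(C)C)(C(C)C)C(C)C | intermediate
32 | (9Z)-16-[(triisopropylsilyl)oxy]hexadec-9-enoic acid | OC(=O)CCCCCCC/C=C\CCCCCCO[Si](C(C)C)(C(C)C)C(C)C | intermediate
33 | mixed anhydride of 32 with 2,4,6-trichlorobenzoic acid (not isolated) | O=C(OC(=O)CCCCCCC/C=C\CCCCCCO[Si](C(C)C)(C(C)C)C(C)C)c1c(Cl)cc(Cl)cc1Cl | intermediate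
34 | C10 (9Z)-16-(TIPSO)hexadec-9-enoate, C15 OTES, C13 OTIPS, allyl ester | C[C@@]1(CO[Si](C(C)C)(C(C)C)C(C)C)[C@@H]2C[C@]3([C@@H](OC(=O)CCCCCCC/C=C\CCCCCCO[Si](C(C)C)(C(C)C)C(C)C)C=C2C(=O)OCC=C)[C@@H](CO[Si](CC)(CC)CC)CC[C@@H]13 | intermediate
35 | C15 primary alcohol | C[C@@]1(CO[Si](C(C)C)(C(C)C)C(C)C)[C@@H]2C[C@]3([C@@H](OC(=O)CCCCCCC/C=C\CCCCCCO[Si](C(C)C)(C(C)C)C(C)C)C=C2C(=O)OCC=C)[C@@H](CO)CC[C@@H]13 | intermediate
36 | C15 aldehyde, allyl ester | C[C@@]1(CO[Si](C(C)C)(C(C)C)C(C)C)[C@@H]2C[C@]3([C@@H](OC(=O)CCCCCCC/C=C\CCCCCCO[Si](C(C)C)(C(C)C)C(C)C)C=C2C(=O)OCC=C)[C@@H](C=O)CC[C@@H]13 | intermediate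
37 | C12 carboxylic acid, both primary hydroxyls as TIPS ethers | C[C@@]1(CO[Si](C(C)C)(C(C)C)C(C)C)[C@@H]2C[C@]3([C@@H](OC(=O)CCCCCCC/C=C\CCCCCCO[Si](C(C)C)(C(C)C)C(C)C)C=C2C(=O)O)[C@@H](C=O)CC[C@@H]13 | intermediate
38 | CNP0148862.1 | C[C@@]1(CO)[C@@H]2C[C@]3([C@@H](OC(=O)CCCCCCC/C=C\CCCCCCO)C=C2C(=O)O)[C@@H](C=O)CC[C@@H]13 | target

**Totals**
Total step count: 24. Longest linear sequence: 20 steps (from 1 through steps 1, 2, 4–16 and 20–24).

**Steps most likely to fail**

1. Step 9 (Pauson–Khand). Insertion of the trisubstituted alkene, held in the seven-membered silylene ring between C10 and C11, may be too slow, so the cobalt complex is decomplexed or reduced before it cyclises.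
Fallback: the tether is moved to after the cycloaddition. The route sets out from 12, whose exocyclic methylene belongs to the precedented alkene class. N-oxide-promoted cyclisation of 12 should give the C2-unsubstituted tricyclic enone F1 with free C10 hydroxyl. The kinetic α'-enolate of F1 (LiN(SiMe3)2, two equivalents) is hydroxymethylated at C2 with gaseous formaldehyde to the C2-hydroxymethyl enone F2 as a mixture of C2 epimers. Treatment of F2 with i-Pr2SiCl2 and imidazole closes the silylene: the C2 epimers interconvert through the C3 enol and only the one with C15 syn to O10 can form the seven-membered ring. This comes back to the route at 16.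

2. Step 11 (reductive allylic transposition). The Mitsunobu displacement at the hindered allylic C3 may be outrun by elimination to a diene, or the strain of the trans ring fusion being formed may slow hydrogen transfer so that the diazene decays by other paths.
Fallback: the route sets out from 17, which is formylated with formic acetic anhydride and pyridine to the C3 formate F3. Pd(OAc)2 and P(n-Bu)3 in dioxane then hydrogenolyse the allylic formate: zerovalent palladium ionises with inversion (metal on the C11 face), the formate loses CO2, and the palladium hydride transfers hydrogen to the more substituted terminus C5 from the metal's face. This comes back to the route at 20.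

3. Step 6 (reduction and resolution). Reagent control may fail to override the substrate's preference for hydride attack anti to the C7 arm, so that both enantiomers give mainly cis-dienol and little trans-dienol is obtained.
Fallback: the route sets out from racemic 11. Luche reduction (NaBH4, CeCl3·7H2O) under substrate control gives the racemic cis-dienol F4. Mitsunobu inversion with 4-nitrobenzoic acid, using the preformed PPh3/DIAD betaine to keep free phosphine away from cobalt, gives the racemic trans 4-nitrobenzoate F5, and K2CO3 in MeOH releases racemic 12. Esterification with (S)-2-methoxy-2-phenylacetic acid (DCC, DMAP) and chromatographic separation of the two diastereomeric esters gives the (S)-2-methoxy-2-phenylacetate F6 of the needed enantiomer, and K2CO3 in MeOH comes back to the route at 12.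

Further compounds
F1 | step 9 | tricyclic enone from the exocyclic-methylene complex (C2 = CH2, free C10 hydroxyl, C13 OTIPS, C12 methyl ester) | C[C@@]1(CO[Si](C(C)C)(C(C)C)C(C)C)[C@@H]2C[C@]3([C@@H](O)C=C2C(=O)OC)CC(=O)C=C13
F2 | step 9 | C2-hydroxymethyl enone, both C2 epimers | C[C@@]1(CO[Si](C(C)C)(C(C)C)C(C)C)[C@@H]2C[C@]3([C@@H](O)C=C2C(=O)OC)C(CO)C(=O)C=C13
F3 | step 11 | C3 formate of 17 | C[C@@]1(CO[Si](C(C)C)(C(C)C)C(C)C)[C@@H]2C[C@]3([C@@H](O[Si](C(C)C)(C(C)C)OC4)C=C2C(=O)OC)[C@@H]4[C@@H](OC=O)C=C13
F4 | step 6 | racemic cis-dienol (C10 epimer of 12), cobalt-complexed | C=C1C[C@@H]([C@@](C)(CO[Si](C(C)C)(C(C)C)C(C)C)C56C7[Co]5(=C=O)(=C=O)(=C=O)[Co]67(=C=O)(=C=O)=C=O)C(C(=O)OC)=C[C@H]1O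
F5 | step 6 | racemic trans C10 4-nitrobenzoate, cobalt-complexed | C=C1C[C@@H]([C@@](C)(CO[Si](C(C)C)(C(C)C)C(C)C)C56C7[Co]5(=C=O)(=C=O)(=C=O)[Co]67(=C=O)(=C=O)=C=O)C(C(=O)OC)=C[C@@H]1OC(=O)c2ccc(cc2)[N+](=O)[O-]
F6 | step 6 | C10 (S)-2-methoxy-2-phenylacetate of 12, cobalt-complexed | C=C1C[C@@H]([C@@](C)(CO[Si](C(C)C)(C(C)C)C(C)C)C56C7[Co]5(=C=O)(=C=O)(=C=O)[Co]67(=C=O)(=C=O)=C=O)C(C(=O)OC)=C[C@@H]1OC(=O)[C@@H](OC)c2ccccc2
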